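**Strategy.** The furanone-bridged ten-membered ring is disconnected across C2–C5. Its diene C2=C3–C4=C5 (E within the carbocycle at C2=C3, Z at C4=C5, with C3 tied to the C10 oxygen) is what conrotatory opening of a cis-fused cyclobutene gives. The precursor is therefore a Z-cyclooct-2-enone (ring atoms C1, C2, C5–C10) carrying a 1-propynyl ether on the C10 oxygen, a silylethynyl group at C7, a silyl ether at C6 and an 8,9-acetonide. Irradiation joins C2–C3 and C4–C5, and thermal opening then delivers furanone, diene and ten-membered ring in one operation. The cyclooctenone comes from L-tartrate by chelation-controlled C10 construction, allenylzinc propargylation and ring-closing metathesis. Pd-catalysed cyclocarbonylation closes the methylene lactone afterwards.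

Key step: step 18

Remark on numbering: germacranolide locants are used throughout (C1 ketone, C2=C3 furanone alkene, C4=C5, C6 lactone carbinol, C7, C8 ester carbinol, C9 free carbinol, C10 quaternary, C11–C13 lactone carbons).
Assumption: the C1 carbinol made by vinyl addition is carried as a mixture of epimers (SMILES leave C1 undefined), because this centre is oxidised to the ketone before the key step.
Design of the photosubstrate: the 8,9-diol is an acetonide (no arene or benzylic C–H near the excited enone), the alkyne carries SiEt3 (stable to carbonate), and the C1 ketone is unveiled only immediately before irradiation.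

Step 1
Reactants: 1 dimethyl 2,3-O-isopropylidene-L-tartrate; 2 N,O-dimethylhydroxylamine hydrochloride
Product: 3 bis-Weinreb amide (4R,5R)-N4,N5-dimethoxy-N4,N5,2,2-tetramethyl-1,3-dioxolane-4,5-dicarboxamide
Conditions: MeNHOMe·HCl, i-PrMgCl, THF, −20 °C
Reagents that add atoms: N,O-dimethylhydroxylamine hydrochloride, CNOC.Cl
Why: Direct aminolysis of both esters by the chloromagnesium amide of MeNHOMe (Weinreb amide formation) is fast at −20 °C and leaves the two dioxolane stereocentres (C8, C9) untouched.

Step 2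
Reactants: 3 bis-Weinreb amide; 4 ethyl vinyl ether
Product: 5 mono-ketone (4R,5R)-5-(2-ethoxyacryloyl)-N-methoxy-N,2,2-trimethyl-1,3-dioxolane-4-carboxamide
Conditions: CH2=CHOEt, t-BuLi, THF, −78 → 0 °C; then 3 (1.2 equiv), −78 °C; aq. NH4Cl
Reagents that add atoms: ethyl vinyl ether, C=COCC
Why: Weinreb ketone synthesis with 1-ethoxyvinyllithium as a masked C1 carboxyl stops at the ketone through the chelated tetrahedral intermediate, and with the C2-symmetric diamide in slight excess at −78 °C mono-acylation should dominate (either amide gives the same product; unreacted 3 is recovered).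

Step 3
Reactants: 5 mono-ketone; 6 methylmagnesium bromide
Product: 7 (10R)-tertiary alcohol (4R,5R)-5-[(2R)-3-ethoxy-2-hydroxybut-3-en-2-yl]-N-methoxy-N,2,2-trimethyl-1,3-dioxolane-4-carboxamide
Conditions: MeMgBr (1.2 equiv), THF, −78 °C
Reagents that add atoms: methylmagnesium bromide, C[Mg]Br
Why: Chelation-controlled Grignard addition (Cram cyclic model) has magnesium bridging the ketone and the more basic dioxolane oxygen on C9, so methyl adds anti to C8 and sets C10 as R, while the ketone outpaces the Weinreb amide at −78 °C; adding the C1 unit first and methyl second is what gives this epimer.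

Step 4
Reactants: 7 tertiary alcohol; 8 ozone
Product: 9 hydroxy ester ethyl (2R)-2-hydroxy-2-{(4R,5R)-5-[methoxy(methyl)carbamoyl]-2,2-dimethyl-1,3-dioxolan-4-yl}propanoate
Conditions: O3, CH2Cl2, pyridine (cat.), −78 °C; Me2S
Reagents that add atoms: ozone, [O-][O+]=O
Why: Ozonolysis of the electron-rich enol ether cleaves C=CH2 and leaves the ethoxy-bearing carbon as the ethyl ester, unmasking C1 while no other alkene is yet in the molecule.

Step 5
Reactants: 9 hydroxy ester; 10 (triethylsilyl)acetylene
Product: 11 ynone ethyl (2R)-2-hydroxy-2-{(4R,5R)-2,2-dimethyl-5-[3-(triethylsilyl)prop-2-ynoyl]-1,3-dioxolan-4-yl}propanoate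
Conditions: HC≡CSiEt3, n-BuLi, THF, −78 °C; then 9, −78 → −20 °C; aq. NH4Cl
Reagents that add atoms: (triethylsilyl)acetylene, C#C[Si](CC)(CC)CC
Why: Weinreb ketone synthesis with a lithium acetylide, in which the first equivalent forms the tertiary alkoxide that (together with full α-substitution) shields the C1 ester and the second adds once to the amide.

Step 6
Reactants: 11 ynone
Product: 12 (7S)-propargylic alcohol ethyl (2R)-2-hydroxy-2-{(4R,5S)-5-[(1S)-1-hydroxy-3-(triethylsilyl)prop-2-yn-1-yl]-2,2-dimethyl-1,3-dioxolan-4-yl}propanoate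
Conditions: RuCl[(R,R)-TsDPEN](p-cymene) (2 mol %), i-PrOH, rt
Reagents that add atoms: none
Why: Noyori-type asymmetric transfer hydrogenation of an alkynyl ketone is reagent-controlled (this catalyst enantiomer gives R carbinols from methyl alkynyl ketones, which is 7S here by priority change) and its neutral conditions spare ester and acetonide.

Step 7
Reactants: 12 propargylic alcohol; 13 methanesulfonyl chloride
Product: 14 C7 mesylate of 12
Conditions: MsCl, Et3N, CH2Cl2, −40 °C
Reagents that add atoms: methanesulfonyl chloride, CS(=O)(=O)Cl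
Why: Sulfonylation takes the secondary propargylic alcohol only, because the tertiary hydroxyl on C10 is too hindered to react at −40 °C.

Step 8
Reactants: 14 mesylate; 15 acrolein
Product: 16 anti homopropargylic alcohol (6R,7S) ethyl (2R)-2-hydroxy-2-{(4R,5S)-5-[(3S,4R)-4-hydroxy-1-(triethylsilyl)hex-5-en-1-yn-3-yl]-2,2-dimethyl-1,3-dioxolan-4-yl}propanoate
Conditions: CH2=CHCHO, Pd(OAc)2 (5 mol %), PPh3 (5 mol %), Et2Zn (4 equiv), THF, −78 → −20 °C
Reagents that add atoms: acrolein, C=CC=O
Why: Pd-catalysed umpolung propargylation, in which zerovalent palladium displaces the mesylate anti (SN2′), ethyl transfer from Et2Zn gives a configurationally defined allenylzinc, and its SE2′ addition to acrolein through a chair-like cyclic transition state gives the anti adduct, so C7 is set with net inversion of the mesylate centre (7S, as needed) and C6 arises as the 6R epimer that step 9 corrects.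

Step 9
Reactants: 16 anti adduct; 17 4-nitrobenzoic acid
Product: 18 (6S)-4-nitrobenzoate of the C6-inverted alcohol
Conditions: 4-O2NC6H4CO2H, PPh3, DIAD, toluene, 0 °C → rt
Reagents that add atoms: 4-nitrobenzoic acid, OC(=O)c1ccc(cc1)[N+](=O)[O-]
Why: Mitsunobu esterification inverts C6 by SN2 attack of the carboxylate on the oxyphosphonium ion, giving the 6S configuration of the target (O6 and the alkynyl group now cis-disposed for the later cis-fused lactone), the tertiary hydroxyl being inert.

Step 10
Reactants: 18 nitrobenzoate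
Product: 19 (6S,7S)-homopropargylic alcohol
Conditions: K2CO3, EtOH, 0 °C
Reagents that add atoms: none
Why: Carbonate-catalysed transesterification cleaves the electron-poor aryl ester at 0 °C, with ethanol as solvent keeping the hindered C1 ethyl ester unchanged and the C–SiEt3 bond intact.

Step 11
Reactants: 19 alcohol; 20 chlorotriethylsilane
Product: 21 6-O-triethylsilyl ether of 19
Conditions: Et3SiCl, imidazole, CH2Cl2, 0 °C
Reagents that add atoms: chlorotriethylsilane, CC[Si](Cl)(CC)CC
Why: Silylation with Et3SiCl–imidazole takes only the secondary allylic hydroxyl and leaves the tertiary C10 hydroxyl free for the next step.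

Step 12
Reactants: 21 silyl ether; 22 trichloroethylene
Product: 23 10-O-[(E)-1,2-dichlorovinyl] ether of 21
Conditions: KH (1.1 equiv), THF, 0 °C; Cl2C=CHCl, −50 °C → rt
Reagents that add atoms: trichloroethylene, ClC=C(Cl)Cl
Why: Addition of the potassium alkoxide to dichloroacetylene generated in situ from trichloroethylene (the standard entry to 1,2-dichlorovinyl ethers) also works for tertiary alkoxides, and at this stage the substrate has no acidic C–H next to a carbonyl.

Step 13
Reactants: 23 dichlorovinyl ether ester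
Product: 24 C1 aldehyde
Conditions: i-Bu2AlH (1.2 equiv), CH2Cl2, −78 °C; aq. potassium sodium tartrate
Reagents that add atoms: none
Why: Partial ester reduction with i-Bu2AlH at −78 °C stops at the aluminium hemiacetal and gives the aldehyde on work-up, while the chloro enol ether, silyl groups and alkyne are inert.

Step 14
Reactants: 24 aldehyde; 25 vinylmagnesium bromide
Product: 26 C1 vinyl carbinol (both C1 epimers)
Conditions: CH2=CHMgBr, THF, −78 °C
Reagents that add atoms: vinylmagnesium bromide, C=C[Mg]Br
Why: Grignard 1,2-addition to the non-enolisable neopentyl aldehyde installs the second vinyl group, and the new C1 centre need not be controlled because it is oxidised in step 17.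

Step 15
Reactants: 26 diene
Product: 27 (Z)-cyclooct-2-en-1-ol (ring C1, C2, C5–C10; C1 epimers)
Conditions: second-generation Grubbs catalyst RuCl2(=CHPh)(PCy3)(H2IMes) (10 mol %), CH2Cl2 (2 mM), 40 °C
Reagents that add atoms: none
Why: Ring-closing metathesis of the two monosubstituted alkenes can only give the Z-cyclooctene, is driven by loss of ethene and is helped by the gauche bias of the trans-dioxolane, while the trisubstituted chloro enol ether and the silylalkyne are poor metathesis partners.

Step 16
Reactants: 27 cyclooctenol; 28 iodomethane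
Product: 32 10-O-(1-propynyl) cyclooctenol (C1 epimers), via silyl ether 29 (not isolated), via lithium alkynyl ether 30 (not isolated), via silylated propynyl ether 31 (not isolated)
Conditions: n-BuLi (1.0 equiv), THF, −78 °C, then Me3SiCl (1.0 equiv), → 0 °C; n-BuLi (2.3 equiv), −78 → −40 °C; MeI, DMPU, −78 → 0 °C; K2CO3, MeOH, 0 °C
Reagents that add atoms: iodomethane, CI
Why: The dichlorovinyl ether is converted by n-BuLi (vinylic deprotonation, loss of LiCl, chlorine–lithium exchange) into the lithium alkynyl ether, which MeI methylates on carbon (the standard alkynyl ether synthesis), with the C1 hydroxyl masked as a transient trimethylsilyl ether that the methanolic carbonate work-up removes.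

Step 17
Reactants: 32 propynyl ether alcohol
Product: 33 photosubstrate, (Z)-cyclooct-2-enone with 10-O-(1-propynyl), 7-(triethylsilylethynyl), 6-O-SiEt3 and 8,9-acetonide
Conditions: Dess–Martin periodinane, NaHCO3, CH2Cl2, 0 °C; used at once
Reagents that add atoms: none
Why: Dess–Martin oxidation of the allylic alcohol under bicarbonate buffer at 0 °C gives the Z-enone without acid or heat, neither of which the tertiary alkynyl ether would tolerate, and both C1 epimers converge.

Step 18
Reactants: 33 photosubstrate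
Product: 35 furanone-bridged (4Z)-cyclodecadiene, via cyclobutene 34 (not isolated)
Conditions: hν (350 nm, Pyrex), degassed CH2Cl2 (2 mM), 0 °C; then dark, 25 → 50 °C
Reagents that add atoms: none
Why: Proposed new method: excitation of the Z-cyclooctenone gives the triplet enone, whose C2 bonds to the oxygen-bearing alkyne carbon C3 (5-exo-dig closure of the oxacycle through the three-atom link C1–C10–O), and the vinyl radical at C4 then recombines with C5 (four-membered ring closure) to give the cis-fused 1-alkoxycyclobutene 34. On warming, 34 undergoes thermal four-electron conrotatory opening of the C2–C5 bond, so the ten-membered ring arises by ring expansion of the eight-membered one and not by end-to-end cyclisation, and the oxacycle is left as the 3(2H)-furanone. The closest known reactions are intramolecular enone–alkyne [2+2] photocycloadditions to bicyclo[3.2.0]heptene-type cyclobutenes and the thermal opening of cis-bicyclo[6.2.0]dec-9-enes to cis,trans-cyclodeca-1,3-dienes; an ynol ether tethered through the α′-oxygen of the enone has not been used in this way. No stereocentre is created in 35: C2 and C5 of 34 are set cis by the C10–O tether and erased on opening, while C6–C10 are untouched. The step needs head-to-head regiochemistry and Z geometry at C4=C5; the short tether allows only C2–C3/C4–C5 bonding (the silylalkyne on C7 could reach the enone only through a bicyclo[2.1.1]hexene), and because the five-membered ring forces C1 to rotate outward at C2, conrotation sends C6 inward at C5, which is 4Z. Irradiating at 0 °C guards the tertiary alkynyl ether against retro-ene loss of methylketene, and strain in the bridgehead cyclobutene together with formation of the vinylogous ester should let the opening run at or just above room temperature.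

Step 19
Reactants: 35 furanone-bridged cyclodecadiene
Product: 36 C6 alcohol with terminal alkyne at C7
Conditions: Bu4NF, AcOH, THF, 0 °C
Reagents that add atoms: none
Why: Fluoride cleaves the O–SiEt3 and C(sp)–SiEt3 bonds together, and acetic acid buffering protects the furanone from base.

Step 20
Reactants: 36 hydroxy alkyne; 37 carbon monoxide
Product: 38 α-methylene-γ-butyrolactone (6,12-olide) 8,9-acetonide
Conditions: PdCl2 (10 mol %), SnCl2 (10 mol %), PPh3 (20 mol %), CO (7 atm), MeCN, 70 °C
Reagents that add atoms: carbon monoxide, [C-]#[O+]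
Why: Pd-catalysed cyclocarbonylation of a homopropargylic alcohol, in which an alkoxycarbonyl–palladium species formed from the C6 hydroxyl and CO adds syn across the alkyne and protonolysis gives the α-methylene lactone, cis-fused because O6 and the ethynyl group are cis on the ring, while O8 and O9 are masked so only the C6 hydroxyl can lactonise.

Step 21
Reactants: 38 lactone acetonide
Product: 39 8,9-diol
Conditions: CF3CO2H–H2O (9:1), 0 °C
Reagents that add atoms: none
Why: Acid hydrolysis of the strained trans-fused dioxolane proceeds at 0 °C, conditions to which the furanone, the diene and the methylene lactone are stable.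

Step 22
Reactants: 39 diol; 40 methacrylic anhydride
Product: 41 target CNP0252578.4 (6S,7S,8S,9R,10R)
Conditions: methacrylic anhydride (1.1 equiv), Et3N, DMAP (cat.), CH2Cl2, −20 °C
Reagents that add atoms: methacrylic anhydride, C=C(C)C(=O)OC(=O)C(C)=C
Why: DMAP-catalysed acylation should take the C8 hydroxyl selectively because the C9 hydroxyl is neopentylic (next to the fully substituted C10), and low temperature with one equivalent of anhydride limits bis-acylation and acyl migration.

**Compound list**

1 | dimethyl (4R,5R)-2,2-dimethyl-1,3-dioxolane-4,5-dicarboxylate (dimethyl 2,3-O-isopropylidene-L-tartrate) | COC(=O)[C@@H]1OC(C)(C)O[C@H]1C(=O)OC | starting material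
2 | N,O-dimethylhydroxylamine hydrochloride | CNOC.Cl | starting material
3 | (4R,5R)-N4,N5-dimethoxy-N4,N5,2,2-tetramethyl-1,3-dioxolane-4,5-dicarboxamide | CON(C)C(=O)[C@@H]1OC(C)(C)O[C@H]1C(=O)N(C)OC | intermediate
4 | ethyl vinyl ether | C=COCC | starting material
5 | (4R,5R)-5-(2-ethoxyacryloyl)-N-methoxy-N,2,2-trimethyl-1,3-dioxolane-4-carboxamide (C10 ketone, C7 Weinreb amide) | C=C(OCC)C(=O)[C@@H]1OC(C)(C)O[C@H]1C(=O)N(C)OC | intermediate
6 | methylmagnesium bromide | C[Mg]Br | starting material
7 | (4R,5R)-5-[(2R)-3-ethoxy-2-hydroxybut-3-en-2-yl]-N-methoxy-N,2,2-trimethyl-1,3-dioxolane-4-carboxamide (10R tertiary alcohol) | C=C(OCC)[C@](C)(O)[C@@H]1OC(C)(C)O[C@H]1C(=O)N(C)OC | intermediate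
8 | ozone | [O-][O+]=O | starting material
9 | ethyl (2R)-2-hydroxy-2-{(4R,5R)-5-[methoxy(methyl)carbamoyl]-2,2-dimethyl-1,3-dioxolan-4-yl}propanoate | CCOC(=O)[C@](C)(O)[C@@H]1OC(C)(C)O[C@H]1C(=O)N(C)OC | intermediate
10 | (triethylsilyl)acetylene | C#C[Si](CC)(CC)CC | starting material
11 | ethyl (2R)-2-hydroxy-2-{(4R,5R)-2,2-dimethyl-5-[3-(triethylsilyl)prop-2-ynoyl]-1,3-dioxolan-4-yl}propanoate (C7 ynone) | CCOC(=O)[C@](C)(O)[C@@H]1OC(C)(C)O[C@H]1C(=O)C#C[Si](CC)(CC)CC | intermediate
12 | ethyl (2R)-2-hydroxy-2-{(4R,5S)-5-[(1S)-1-hydroxy-3-(triethylsilyl)prop-2-yn-1-yl]-2,2-dimethyl-1,3-dioxolan-4-yl}propanoate (7S propargylic alcohol) | CCOC(=O)[C@](C)(O)[C@@H]1OC(C)(C)O[C@H]1[C@@H](O)C#C[Si](CC)(CC)CC | intermediate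
13 | methanesulfonyl chloride | CS(=O)(=O)Cl | starting material
14 | C7 methanesulfonate of 12 | CCOC(=O)[C@](C)(O)[C@@H]1OC(C)(C)O[C@H]1[C@@H](OS(C)(=O)=O)C#C[Si](CC)(CC)CC | intermediate
15 | acrolein | C=CC=O | starting material
16 | ethyl (2R)-2-hydroxy-2-{(4R,5S)-5-[(3S,4R)-4-hydroxy-1-(triethylsilyl)hex-5-en-1-yn-3-yl]-2,2-dimethyl-1,3-dioxolan-4-yl}propanoate (anti adduct, 6R,7S) | CCOC(=O)[C@](C)(O)[C@@H]1OC(C)(C)O[C@H]1[C@@H](C#C[Si](CC)(CC)CC)[C@H](O)C=C | intermediate
17 | 4-nitrobenzoic acid | OC(=O)c1ccc(cc1)[N+](=O)[O-] | starting material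
18 | 6-O-(4-nitrobenzoyl) ester with inverted C6 (6S,7S) | CCOC(=O)[C@](C)(O)[C@@H]1OC(C)(C)O[C@H]1[C@@H](C#C[Si](CC)(CC)CC)[C@@H](OC(=O)c2ccc(cc2)[N+](=O)[O-])C=C | intermediate
19 | (6S,7S)-homopropargylic alcohol (C6 epimer of 16) | CCOC(=O)[C@](C)(O)[C@@H]1OC(C)(C)O[C@H]1[C@@H](C#C[Si](CC)(CC)CC)[C@@H](O)C=C | intermediate
20 | chlorotriethylsilane | CC[Si](Cl)(CC)CC | starting material
21 | 6-O-triethylsilyl ether of 19 (C10 hydroxyl free) | CCOC(=O)[C@](C)(O)[C@@H]1OC(C)(C)O[C@H]1[C@@H](C#C[Si](CC)(CC)CC)[C@@H](O[Si](CC)(CC)CC)C=C | intermediate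
22 | trichloroethylene | ClC=C(Cl)Cl | starting material
23 | 10-O-[(E)-1,2-dichlorovinyl] ether of 21 (C1 ethyl ester) | CCOC(=O)[C@](C)(O/C(Cl)=C\Cl)[C@@H]1OC(C)(C)O[C@H]1[C@@H](C#C[Si](CC)(CC)CC)[C@@H](O[Si](CC)(CC)CC)C=C | intermediate
24 | C1 aldehyde corresponding to 23 | O=C[C@](C)(O/C(Cl)=C\Cl)[C@@H]1OC(C)(C)O[C@H]1[C@@H](C#C[Si](CC)(CC)CC)[C@@H](O[Si](CC)(CC)CC)C=C | intermediate
25 | vinylmagnesium bromide | C=C[Mg]Br | starting material
26 | C1 vinyl carbinol, acyclic 1,9-diene for ring closure (C1 epimer mixture) | C=CC(O)[C@](C)(O/C(Cl)=C\Cl)[C@@H]1OC(C)(C)O[C@H]1[C@@H](C#C[Si](CC)(CC)CC)[C@@H](O[Si](CC)(CC)CC)C=C | intermediate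
27 | (Z)-cyclooct-2-en-1-ol with 10-methyl-10-O-(E-1,2-dichlorovinyl), 8,9-acetonide, 7-(triethylsilylethynyl), 6-O-SiEt3 (C1 epimer mixture) | CC1(C)O[C@H]2[C@@H](C#C[Si](CC)(CC)CC)[C@@H](O[Si](CC)(CC)CC)/C=C\C(O)[C@](C)(O/C(Cl)=C\Cl)[C@@H]2O1 | intermediate
28 | iodomethane | CI | starting material
29 | 1-O-trimethylsilyl ether of 27 | CC1(C)O[C@H]2[C@@H](C#C[Si](CC)(CC)CC)[C@@H](O[Si](CC)(CC)CC)/C=C\C(O[Si](C)(C)C)[C@](C)(O/C(Cl)=C\Cl)[C@@H]2O1 | intermediate
30 | lithium alkynyl ether (10-O-lithioethynyl, 1-O-SiMe3) | CC1(C)O[C@H]2[C@@H](C#C[Si](CC)(CC)CC)[C@@H](O[Si](CC)(CC)CC)/C=C\C(O[Si](C)(C)C)[C@](C)(OC#C[Li])[C@@H]2O1 | intermediate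
31 | 10-O-(1-propynyl) ether, 1-O-SiMe3 | CC1(C)O[C@H]2[C@@H](C#C[Si](CC)(CC)CC)[C@@H](O[Si](CC)(CC)CC)/C=C\C(O[Si](C)(C)C)[C@](C)(OC#CC)[C@@H]2O1 | intermediate
32 | 10-O-(1-propynyl) (Z)-cyclooct-2-en-1-ol (C1 epimer mixture) | CC1(C)O[C@H]2[C@@H](C#C[Si](CC)(CC)CC)[C@@H](O[Si](CC)(CC)CC)/C=C\C(O)[C@](C)(OC#CC)[C@@H]2O1 | intermediate
33 | (Z)-cyclooct-2-enone with 10-methyl-10-O-(1-propynyl), 8,9-acetonide, 7-(triethylsilylethynyl), 6-O-SiEt3 (photosubstrate) | CC1(C)O[C@H]2[C@@H](C#C[Si](CC)(CC)CC)[C@@H](O[Si](CC)(CC)CC)/C=C\C(=O)[C@](C)(OC#CC)[C@@H]2O1 | intermediate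
34 | tricyclic cyclobutene: C2–C3=C4–C5 four-membered ring cis-fused to the eight-membered ring, with the C1–C2–C3–O–C10 oxacycle | O=C1[C@H]2C3=C(C)[C@H]2[C@H](O[Si](CC)(CC)CC)[C@H](C#C[Si](CC)(CC)CC)[C@@H]4OC(C)(C)O[C@H]4[C@@]1(C)O3 | intermediate
35 | furanone-bridged ten-membered ring, 4Z alkene, 8,9-acetonide, 7-(triethylsilylethynyl), 6-O-SiEt3 | CC1(C)O[C@H]2[C@@H](C#C[Si](CC)(CC)CC)[C@@H](O[Si](CC)(CC)CC)/C=C(/C)C3=CC(=O)[C@](C)(O3)[C@@H]2O1 | intermediate
36 | 6-hydroxy-7-ethynyl furanone macrocycle, 8,9-acetonide | CC1(C)O[C@H]2[C@@H](C#C)[C@@H](O)/C=C(/C)C3=CC(=O)[C@](C)(O3)[C@@H]2O1 | intermediate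
37 | carbon monoxide | [C-]#[O+] | starting material
38 | cis-fused α-methylene-γ-butyrolactone (6,12-olide), 8,9-acetonide | CC1(C)O[C@H]2[C@H]3C(=C)C(=O)O[C@H]3/C=C(/C)C4=CC(=O)[C@](C)(O4)[C@@H]2O1 | intermediate
39 | 8,9-diol of the furanone lactone | O[C@H]1[C@H]2C(=C)C(=O)O[C@H]2/C=C(/C)C2=CC(=O)[C@](C)(O2)[C@@H]1O | intermediate
40 | methacrylic anhydride | C=C(C)C(=O)OC(=O)C(C)=C | starting material
41 | CNP0252578.4, 8-O-methacrylate (6S,7S,8S,9R,10R) | C=C(C)C(=O)O[C@H]1[C@H]2C(=C)C(=O)O[C@H]2/C=C(/C)C2=CC(=O)[C@](C)(O2)[C@@H]1O | target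

**Step count and risks**

Total step count: 22. Longest linear sequence: 22 steps (from 1).

Steps most likely to fail:

1. Step 18 (the proposed new method). Light-induced Z→E isomerisation of the ring alkene may outrun cycloaddition, leading to dimers or to a trans-fused cyclobutene that would open to the 4E diene. Retro-ene fragmentation of the tertiary alkynyl ether may compete, or the cyclobutene may resist opening. Fallback by known chemistry, building the furanone first and closing the large ring last: the route is left at silyl ether 21. Reduction with i-Bu2AlH gives the α-hydroxy aldehyde F1, and addition of the lithium acetylide of 2-methylbut-1-en-3-yne gives the enynyl diol F2. MnO2 oxidises only the propargylic alcohol to the α′-hydroxy ynone F3, and Et2NH-mediated 5-endo cyclisation gives the 3(2H)-furanone with an isopropenyl group on C3 F4. Ring-closing metathesis between that isopropenyl group and the C5 vinyl group (second-generation Grubbs catalyst, high dilution) forms C4=C5 and rejoins the route at 35.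

2. Step 15. Oligomerisation may outrun closure of the eight-membered ring, or the catalyst may be consumed by the chloro enol ether. Fallback, closing the ring at C1–C2 by organochromium addition: from 23, selective ozonolysis of the terminal vinyl group gives the C5 aldehyde F5. Stork–Zhao olefination (Ph3P=CHI from the phosphonium iodide and NaN(SiMe3)2) gives the Z-vinyl iodide F6, and i-Bu2AlH reduction of the ester gives the iodo aldehyde F7. Nozaki–Hiyama–Kishi cyclisation (CrCl2, catalytic NiCl2, DMSO) rejoins the route at 27.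

3. Step 9. Elimination toward the conjugated enyne or SN2′ attack may take the place of clean inversion at the hindered allylic carbinol. Fallback, setting C6 directly with an open-transition-state propargylation: from ynone 11, reduction with RuCl[(S,S)-TsDPEN](p-cymene) gives the C7-epimeric propargylic alcohol F8, and mesylation gives the epimeric mesylate F9. Anti-SN2′ displacement with Bu3SnLi/CuBr·SMe2 gives the allenylstannane F10. BF3·OEt2-promoted anti-SE2′ addition of F10 to acrolein is syn-selective and gives 19 directly (overall retention at C7), rejoining the route at 19.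

Further compounds
F1 | step 18 | (10R)-α-hydroxy aldehyde from 21 | O=C[C@](C)(O)[C@@H]1OC(C)(C)O[C@H]1[C@@H](C#C[Si](CC)(CC)CC)[C@@H](O[Si](CC)(CC)CC)C=C
F2 | step 18 | enynyl diol (C1 epimers) | C=C(C)C#CC(O)[C@](C)(O)[C@@H]1OC(C)(C)O[C@H]1[C@@H](C#C[Si](CC)(CC)CC)[C@@H](O[Si](CC)(CC)CC)C=C
F3 | step 18 | α′-hydroxy ynone | C=C(C)C#CC(=O)[C@](C)(O)[C@@H]1OC(C)(C)O[C@H]1[C@@H](C#C[Si](CC)(CC)CC)[C@@H](O[Si](CC)(CC)CC)C=C
F4 | step 18 | 3(2H)-furanone with C3 isopropenyl and C5 vinyl (metathesis substrate) | C=C(C)C1=CC(=O)[C@](C)(O1)[C@@H]2OC(C)(C)O[C@H]2[C@@H](C#C[Si](CC)(CC)CC)[C@@H](O[Si](CC)(CC)CC)C=C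
F5 | step 15 | C5 aldehyde from 23 | CCOC(=O)[C@](C)(O/C(Cl)=C\Cl)[C@@H]1OC(C)(C)O[C@H]1[C@@H](C#C[Si](CC)(CC)CC)[C@@H](O[Si](CC)(CC)CC)C=O
F6 | step 15 | (Z)-vinyl iodide ester | CCOC(=O)[C@](C)(O/C(Cl)=C\Cl)[C@@H]1OC(C)(C)O[C@H]1[C@@H](C#C[Si](CC)(CC)CC)[C@@H](O[Si](CC)(CC)CC)/C=C\I
F7 | step 15 | (Z)-vinyl iodide C1 aldehyde | O=C[C@](C)(O/C(Cl)=C\Cl)[C@@H]1OC(C)(C)O[C@H]1[C@@H](C#C[Si](CC)(CC)CC)[C@@H](O[Si](CC)(CC)CC)/C=C\I
F8 | step 9 | C7-epimeric propargylic alcohol | CCOC(=O)[C@](C)(O)[C@@H]1OC(C)(C)O[C@H]1[C@H](O)C#C[Si](CC)(CC)CC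
F9 | step 9 | C7-epimeric mesylate | CCOC(=O)[C@](C)(O)[C@@H]1OC(C)(C)O[C@H]1[C@H](OS(C)(=O)=O)C#C[Si](CC)(CC)CC
F10 | step 9 | allenylstannane (C7=C11=C13 bearing SiEt3 and SnBu3, axial chirality from anti SN2′) | CCOC(=O)[C@](C)(O)[C@@H]1OC(C)(C)O[C@H]1C([H])=[C@]=C([Si](CC)(CC)CC)[Sn](CCCC)(CCCC)CCCC
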